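**Plan**
- Retrosynthesis: the aroyl ketone and the CH2OH group are traced back (benzylic carbinol oxidation, lactone reduction) to a cis-fused furo[3,4-c]furanone; in this bicycle the C2–C3 and C4–C5 bonds of the oxolane are then cut together.
- Enabling feature: the C5–O1–C2 triad of the oxolane (benzylic carbon, ring oxygen, CH2) is a carbonyl ylide, and C3–C4 with its two cis carbon substituents is the ring-locked alkene of a 5-aryl butenolide once the oxidation levels of the two side-chain carbons are exchanged.
- Forward: the butenolide (lactone ring) is made first, the oxolane ring is built on it by [3+2] cycloaddition, and the helper lactone ring is then opened with LiAlH4 and the freed benzylic carbinol oxidised to the ketone.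
- Stereochemistry: asymmetric transfer hydrogenation sets the butenolide C5 centre. This centre sends the ylide to the opposite face (C3 and C4 of the target, cis through the ring alkene), endo addition sets C5 of the target, and the controlling centre is finally erased as the ketone.

Key step: step 6

Remark: the SMILES defines the all-cis (3R,4R,5R) oxolane; its hydroxy ketone may equilibrate with a bicyclic hemiketal, and the open form is taken as the target.

**Route**

Step 1
Reactants: 1 3',4',5'-trimethoxyacetophenone; 2 methyl bromoacetate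
Product: 3 methyl 4-oxo-4-(3,4,5-trimethoxyphenyl)butanoate
Conditions: LiN(SiMe3)2, THF, DMPU, −78 °C; then 2, −78 °C to rt
Reagents that add atoms: none
Why: Alkylation of the kinetic lithium enolate of the aryl methyl ketone with the reactive α-bromo ester (SN2) should give the γ-keto ester.

Step 2
Reactants: 3 methyl 4-oxo-4-(3,4,5-trimethoxyphenyl)butanoate
Product: 5 (5S)-5-(3,4,5-trimethoxyphenyl)oxolan-2-one, via hydroxy ester 4 (not isolated)
Conditions: RuCl[(S,S)-TsDPEN](p-cymene) (cat.), HCO2H/Et3N (5:2), 40 °C; then TsOH (cat.), toluene, 60 °C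
Reagents that add atoms: none
Why: Noyori asymmetric transfer hydrogenation of the aryl ketone with the (S,S) catalyst should deliver the (S) carbinol, as it does for aryl alkyl ketones (hydride transfer in a six-membered transition state with the aryl group held by a CH/π contact), and acid then closes the γ-lactone.

Step 3
Reactants: 5 (5S)-5-(3,4,5-trimethoxyphenyl)oxolan-2-one
Product: 6 (5S)-3-(phenylselanyl)-5-(3,4,5-trimethoxyphenyl)oxolan-2-one
Conditions: LiN(i-Pr)2, THF, −78 °C; then PhSeBr, −78 °C
Reagents that add atoms: phenylselanyl bromide (PhSeBr), Br[Se]c1ccccc1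
Why: α-Selenenylation of the lactone lithium enolate should proceed without touching the non-acidic benzylic C5–H; the C3 epimer ratio is irrelevant because C3 becomes sp2 in the next step.

Step 4
Reactants: 6 (5S)-3-(phenylselanyl)-5-(3,4,5-trimethoxyphenyl)oxolan-2-one
Product: 8 (5S)-5-(3,4,5-trimethoxyphenyl)furan-2(5H)-one, via selenoxide 7 (not isolated)
Conditions: H2O2 (30% aq), CH2Cl2, 0 °C to rt
Reagents that add atoms: none
Why: Oxidation to the selenoxide and spontaneous syn elimination toward C4 should give the butenolide under neutral to weakly acidic conditions, so the base-labile C5 centre is not exposed to base.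

Step 5
Reactants: 9 3,4-dimethoxybenzaldehyde; 10 (trimethylsilyl)methanol
Product: 11 4-{bis[(trimethylsilyl)methoxy]methyl}-1,2-dimethoxybenzene
Conditions: 10 (2.5 equiv), PPTS (cat.), benzene, reflux, Dean–Stark
Reagents that add atoms: none
Why: Acid-catalysed acetalisation driven by azeotropic removal of water should give the bis(silylmethyl) acetal, the α-silyl alcohol being stable to mild acid.

Step 6
Reactants: 11 4-{bis[(trimethylsilyl)methoxy]methyl}-1,2-dimethoxybenzene (1.5 equiv); 8 (5S)-5-(3,4,5-trimethoxyphenyl)furan-2(5H)-one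
Product: 14 (3S,3aR,6R,6aS)-6-(3,4-dimethoxyphenyl)-3-(3,4,5-trimethoxyphenyl)tetrahydro-1H,3H-furo[3,4-c]furan-1-one, via chloro ether 12 (not isolated), via carbonyl ylide 13 (not isolated)
Conditions: 11, AcCl (1.0 equiv to 11), MeCN, −20 °C; then 8, CsF (3 equiv), −20 °C to rt
Reagents that add atoms: none
Why: Acetyl chloride should cleave one silylmethoxy group of 11 to give the α-chloro ether 12; ionisation of 12, assisted by the 3,4-dimethoxyphenyl ring, and fluoride attack at silicon amount to a 1,3-elimination that releases the non-stabilised carbonyl ylide 13, which the lactone-activated alkene of 8 traps in a suprafacial 1,3-dipolar [3+2] cycloaddition. The closest known reaction type is the silicon-based 1,3-elimination of α-chloroalkyl silylmethyl ethers with CsF and the cycloaddition of the resulting ylides to activated alkenes. The oxolane ring is closed by a concerted but asynchronous [4π+2π] addition in which the carbanionic CH2 terminus bonds to the β-carbon of the butenolide and the aryl-stabilised oxocarbenium terminus to the α-carbon, which fixes the regiochemistry. The ring-fusion centres C3a and C6a are set cis by the ring-locked Z alkene and in the absolute sense by attack on the face anti to the C5 aryl group of 8, and C6 is set by an endo transition state in which the lactone lies under the E-configured ylide (aryl outside), so that the aryl group ends up cis to the lactone ring. The step therefore needs regio-, face- and endo-selectivity, to be secured respectively by the polarity match, the existing stereocentre and secondary overlap of the lactone carbonyl with the dipole, and it needs C5–H of 8 to stay untouched, for which the sparingly soluble fluoride, the low temperature and the use of 8 as limiting reagent are chosen.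

Step 7
Reactants: 14 (3S,3aR,6R,6aS)-6-(3,4-dimethoxyphenyl)-3-(3,4,5-trimethoxyphenyl)tetrahydro-1H,3H-furo[3,4-c]furan-1-one
Product: 15 (S)-[(3R,4R,5R)-5-(3,4-dimethoxyphenyl)-4-(hydroxymethyl)oxolan-3-yl](3,4,5-trimethoxyphenyl)methanol
Conditions: LiAlH4, THF, 0 °C
Reagents that add atoms: none
Why: Hydride reduction of the lactone should open the helper ring to the 1,4-diol, turning the lactone carbonyl into the CH2OH group without disturbing the stereocentres, since no enolisable carbonyl persists.

Step 8
Reactants: 15 (S)-[(3R,4R,5R)-5-(3,4-dimethoxyphenyl)-4-(hydroxymethyl)oxolan-3-yl](3,4,5-trimethoxyphenyl)methanol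
Product: 16 [(3R,4R,5R)-5-(3,4-dimethoxyphenyl)-4-(hydroxymethyl)oxolan-3-yl](3,4,5-trimethoxyphenyl)methanone
Conditions: MnO2 (activated, excess), CH2Cl2, rt
Reagents that add atoms: none
Why: Activated MnO2 should oxidise the benzylic secondary carbinol far faster than the saturated primary alcohol, and its neutral surface should spare the now enolisable C3 centre, while the hemiketal form of the product has no carbinol hydrogen and cannot be oxidised further.

**Compound list**
1 | 3',4',5'-trimethoxyacetophenone | CC(=O)c1cc(OC)c(OC)c(OC)c1 | starting material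
2 | methyl bromoacetate | COC(=O)CBr | starting material
3 | methyl 4-oxo-4-(3,4,5-trimethoxyphenyl)butanoate | COC(=O)CCC(=O)c1cc(OC)c(OC)c(OC)c1 | intermediate
4 | methyl (4S)-4-hydroxy-4-(3,4,5-trimethoxyphenyl)butanoate | COC(=O)CC[C@@H](c1cc(OC)c(OC)c(OC)c1)O | intermediate
5 | (5S)-5-(3,4,5-trimethoxyphenyl)oxolan-2-one | O=C1CC[C@@H](c2cc(OC)c(OC)c(OC)c2)O1 | intermediate
6 | (5S)-3-(phenylselanyl)-5-(3,4,5-trimethoxyphenyl)oxolan-2-one (C3 epimers) | O=C1C([Se]c2ccccc2)C[C@@H](c3cc(OC)c(OC)c(OC)c3)O1 | intermediate
7 | (5S)-3-(benzeneseleninyl)-5-(3,4,5-trimethoxyphenyl)oxolan-2-one (selenoxide) | O=C1C([Se](=O)c2ccccc2)C[C@@H](c3cc(OC)c(OC)c(OC)c3)O1 | intermediate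
8 | (5S)-5-(3,4,5-trimethoxyphenyl)furan-2(5H)-one | O=C1C=C[C@@H](c2cc(OC)c(OC)c(OC)c2)O1 | intermediate
9 | 3,4-dimethoxybenzaldehyde | COc1ccc(C=O)cc1OC | starting material
10 | (trimethylsilyl)methanol | C[Si](C)(C)CO | starting material
11 | 4-{bis[(trimethylsilyl)methoxy]methyl}-1,2-dimethoxybenzene | COc1ccc(C(OC[Si](C)(C)C)OC[Si](C)(C)C)cc1OC | intermediate
12 | 4-{chloro[(trimethylsilyl)methoxy]methyl}-1,2-dimethoxybenzene (racemic α-chloro ether) | COc1ccc(C(Cl)OC[Si](C)(C)C)cc1OC | intermediate
13 | 3,4-dimethoxybenzaldehyde O-methylide (E carbonyl ylide) | COc1ccc(/C=[O+]/[CH2-])cc1OC | intermediate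
14 | (3S,3aR,6R,6aS)-6-(3,4-dimethoxyphenyl)-3-(3,4,5-trimethoxyphenyl)tetrahydro-1H,3H-furo[3,4-c]furan-1-one | COc1ccc([C@@H]2OC[C@H]([C@@H](c3cc(OC)c(OC)c(OC)c3)O4)[C@@H]2C4=O)cc1OC | intermediate
15 | (S)-[(3R,4R,5R)-5-(3,4-dimethoxyphenyl)-4-(hydroxymethyl)oxolan-3-yl](3,4,5-trimethoxyphenyl)methanol | COc1ccc([C@@H]2OC[C@H]([C@@H](c3cc(OC)c(OC)c(OC)c3)O)[C@@H]2CO)cc1OC | intermediate
16 | [(3R,4R,5R)-5-(3,4-dimethoxyphenyl)-4-(hydroxymethyl)oxolan-3-yl](3,4,5-trimethoxyphenyl)methanone | COc1ccc([C@@H]2OC[C@H](C(=O)c3cc(OC)c(OC)c(OC)c3)[C@@H]2CO)cc1OC | target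

**Count**
Total step count: 8. Longest linear sequence: 7 steps (steps 1, 2, 3, 4, 6, 7, 8); step 5 is a one-step side branch.

**Steps most likely to fail**

Step 6. The process at risk is poor endo/exo selectivity: if the lactone ring approaches the ylide in the exo sense, the 3,4-dimethoxyphenyl group lands on the convex face of the bicycle. The fallback sets out from 8 and 11 and comes back at 14. The cycloaddition is run as above with no demand on endo/exo control, and the C6 epimer (3S,3aR,6S,6aS)-6-(3,4-dimethoxyphenyl)-3-(3,4,5-trimethoxyphenyl)tetrahydro-1H,3H-furo[3,4-c]furan-1-one F1 is carried on. DDQ in CH2Cl2/pH 7 buffer should abstract hydride from the benzylic ether C–H next to the dimethoxyphenyl ring, and water should capture the oxocarbenium ion to give the hemiketal (3S,3aR,6aS)-6-(3,4-dimethoxyphenyl)-6-hydroxy-3-(3,4,5-trimethoxyphenyl)tetrahydro-1H,3H-furo[3,4-c]furan-1-one F2. Ionic hydrogenation (Et3SiH, BF3·OEt2, CH2Cl2, −78 °C) should then deliver hydride to the regenerated oxocarbenium ion from the convex face of the cis-fused bicycle, which forces the aryl group onto the concave face and gives 14. C6 is thus set by substrate-controlled reduction instead of by the cycloaddition.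

Step 8. The process at risk is loss of chemoselectivity or slow conversion on the oxidant surface, which would lead to attack on the primary alcohol or to epimerisation at the enolisable C3 centre. The fallback sets out from 15 and comes back at 16 by a protecting-group detour. TBSCl and imidazole in DMF at 0 °C should silylate the primary alcohol selectively to give (S)-[(3R,4R,5R)-4-{[(tert-butyldimethylsilyl)oxy]methyl}-5-(3,4-dimethoxyphenyl)oxolan-3-yl](3,4,5-trimethoxyphenyl)methanol F3. Dess–Martin periodinane buffered with NaHCO3 should oxidise the remaining carbinol to [(3R,4R,5R)-4-{[(tert-butyldimethylsilyl)oxy]methyl}-5-(3,4-dimethoxyphenyl)oxolan-3-yl](3,4,5-trimethoxyphenyl)methanone F4. HF·pyridine in THF/pyridine at 0 °C should then remove the silyl group under non-basic conditions to give 16.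

Step 1. The process at risk is over-alkylation and proton exchange between the enolate and the more acidic product. The fallback sets out from 1 and comes back at 3. Aldol condensation of 1 with glyoxylic acid (AcOH, reflux) should give (E)-4-oxo-4-(3,4,5-trimethoxyphenyl)but-2-enoic acid F5. Zn dust in AcOH should reduce the activated C=C bond to give 4-oxo-4-(3,4,5-trimethoxyphenyl)butanoic acid F6. Fischer esterification (MeOH, cat. H2SO4, reflux) should give 3.

Further compounds
F1 | step 6 | (3S,3aR,6S,6aS)-6-(3,4-dimethoxyphenyl)-3-(3,4,5-trimethoxyphenyl)tetrahydro-1H,3H-furo[3,4-c]furan-1-one | COc1ccc([C@H]2OC[C@H]([C@@H](c3cc(OC)c(OC)c(OC)c3)O4)[C@@H]2C4=O)cc1OC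
F2 | step 6 | (3S,3aR,6aS)-6-(3,4-dimethoxyphenyl)-6-hydroxy-3-(3,4,5-trimethoxyphenyl)tetrahydro-1H,3H-furo[3,4-c]furan-1-one (C6 anomers) | COc1ccc(C2(O)OC[C@H]([C@@H](c3cc(OC)c(OC)c(OC)c3)O4)[C@@H]2C4=O)cc1OC
F3 | step 8 | (S)-[(3R,4R,5R)-4-{[(tert-butyldimethylsilyl)oxy]methyl}-5-(3,4-dimethoxyphenyl)oxolan-3-yl](3,4,5-trimethoxyphenyl)methanol | COc1ccc([C@@H]2OC[C@H]([C@@H](c3cc(OC)c(OC)c(OC)c3)O)[C@@H]2CO[Si](C)(C)C(C)(C)C)cc1OC
F4 | step 8 | [(3R,4R,5R)-4-{[(tert-butyldimethylsilyl)oxy]methyl}-5-(3,4-dimethoxyphenyl)oxolan-3-yl](3,4,5-trimethoxyphenyl)methanone | COc1ccc([C@@H]2OC[C@H](C(=O)c3cc(OC)c(OC)c(OC)c3)[C@@H]2CO[Si](C)(C)C(C)(C)C)cc1OC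
F5 | step 1 | (E)-4-oxo-4-(3,4,5-trimethoxyphenyl)but-2-enoic acid | O=C(O)/C=C/C(=O)c1cc(OC)c(OC)c(OC)c1
F6 | step 1 | 4-oxo-4-(3,4,5-trimethoxyphenyl)butanoic acid | O=C(O)CCC(=O)c1cc(OC)c(OC)c(OC)c1
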